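**Retrosynthetic overview**
1. The last C–C bond (C6–C7), the stereocentres C6 and C7, and the exocyclic methylene come from a [2,3]-Wittig ring contraction. The substrate is a 13-membered α-(allyloxy) ketone whose allyl part is the butenolide.
2. The key disconnection is the C6–O ether bond of that oxacycle. It is closed by macrocyclising attack of the butenolide CH2OH (C13–OH) on a terminal C5–C6 epoxide, and C5–OH is then oxidised to the ketone.
3. The butenolide comes from the C8–O acrylate, Baylis–Hillman hydroxymethylation (C13) and RCM. The C9–O ester is made by Steglich acylation.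
4. C8 and C9 are set by Brown syn-alkoxyallylboration of an enal. C10 is set by OH-directed epoxidation and hydride opening. C4 comes from (S)-β-citronellene, which supplies 10 of the 15 skeleton carbons.
5. Ring order: butenolide (five-membered), then 13-membered ether, then 10-membered carbocycle fused to the α-methylene lactone.

Assumption: (S)-β-citronellene, allyl methoxymethyl ether and (E)-3-methylpent-2-enoic acid are bought as such.

Atom labels: germacrane numbering of the target is used throughout. C13H2=C11, C12 = lactone C=O, C8 = lactone O–CH, C7 = ring fusion, C6 = CHOH, C5 = ketone, C4 = CH(C15H3), C3–C1 = CH2 groups, C10 = C(OH)(C14H3), C9 = CH–O-acyl.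

Step 1
Reactants: 1 (S)-3,7-dimethylocta-1,6-diene ((S)-β-citronellene)
Product: 3 (2E,6S)-2,6-dimethylocta-2,7-dienal, via allylic alcohol 2 (not isolated)
Conditions: SeO2 (0.3 equiv), t-BuOOH (2.5 equiv), salicylic acid (0.1 equiv), CH2Cl2, 0 °C to rt; washed crude, MnO2 (15 equiv), CH2Cl2, rt
Reagents that add atoms: tert-butyl hydroperoxide CC(C)(C)OO
Why: Riley allylic oxidation (ene reaction then [2,3]-shift) attacks only the electron-rich trisubstituted alkene at its E-methyl group (C9), and MnO2 then oxidises only the allylic alcohol, so the vinyl group and C4 stay untouched.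

Step 2
Reactants: 3 (2E,6S)-2,6-dimethylocta-2,7-dienal; 4 allyl methoxymethyl ether
Product: 7 (3R,4R,5E,9S)-3-(methoxymethoxy)-5,9-dimethylundeca-1,5,10-trien-4-ol, via allylborane 5 (not isolated), via borinate 6 (not isolated)
Conditions: 4, s-BuLi, THF, −78 °C; (−)-Ipc2BOMe; BF3·OEt2; 3, −78 °C to rt; NaOH, H2O2, 0 °C
Reagents that add atoms: allyl methoxymethyl ether (4) C=CCOCOC
Why: Brown asymmetric (Z)-γ-alkoxyallylboration runs through a chair Zimmerman–Traxler transition state, so the Z-borane gives the syn C8/C9 pair and the Ipc groups derived from (+)-α-pinene fix its absolute sense (target configuration at C8 and C9) by clean 1,2-addition.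

Step 3
Reactants: 7 (3R,4R,5E,9S)-3-(methoxymethoxy)-5,9-dimethylundeca-1,5,10-trien-4-ol
Product: 8 (3R,4S,5S,6S,9S)-5,6-epoxy-3-(methoxymethoxy)-5,9-dimethylundeca-1,10-dien-4-ol (C1–C10 epoxide)
Conditions: VO(acac)2 (2 mol %), t-BuOOH, CH2Cl2, 0 °C
Reagents that add atoms: tert-butyl hydroperoxide CC(C)(C)OO
Why: In this hydroxyl-directed vanadium-catalysed epoxidation the C9–OH delivers the peroxide only to the adjacent trisubstituted alkene, and A1,2 strain with the C10 methyl group enforces the erythro (anti) C9–O/C10–O relationship, which sets C10.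

Step 4
Reactants: 8 (3R,4S,5S,6S,9S)-5,6-epoxy-3-(methoxymethoxy)-5,9-dimethylundeca-1,10-dien-4-ol
Product: 9 (3R,4S,5R,9S)-3-(methoxymethoxy)-5,9-dimethylundeca-1,10-diene-4,5-diol
Conditions: LiAlH4, THF, 0 °C to reflux; H2O/aq. NaOH work-up
Reagents that add atoms: none
Why: Hydride opens the 2,3-epoxy alcohol by SN2 attack at C1, the only accessible carbon because C10 is fully substituted, so the C10–O bond is kept and the tertiary alcohol appears with retention.

Step 5
Reactants: 9 (3R,4S,5R,9S)-3-(methoxymethoxy)-5,9-dimethylundeca-1,10-diene-4,5-diol; 10 (E)-3-methylpent-2-enoic acid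
Product: 11 (3R,4S,5R,9S)-5-hydroxy-3-(methoxymethoxy)-5,9-dimethylundeca-1,10-dien-4-yl (E)-3-methylpent-2-enoate
Conditions: 10, DIC, DMAP (0.3 equiv), CH2Cl2, 0 °C to rt
Reagents that add atoms: (E)-3-methylpent-2-enoic acid (10) OC(=O)/C=C(\C)CC
Why: Steglich esterification acylates the only secondary hydroxyl (C9) because the tertiary C10–OH is inert, and carbodiimide activation avoids the vinylketene pathway that would scramble the E-enoate.

Step 6
Reactants: 11 (3R,4S,5R,9S)-5-hydroxy-3-(methoxymethoxy)-5,9-dimethylundeca-1,10-dien-4-yl (E)-3-methylpent-2-enoate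
Product: 12 (3R,4S,5R,9S)-3,5-dihydroxy-5,9-dimethylundeca-1,10-dien-4-yl (E)-3-methylpent-2-enoate
Conditions: conc. HCl (cat.), MeOH, 40 °C
Reagents that add atoms: none
Why: Acid-catalysed transacetalisation moves the MOM acetal onto methanol and frees C8–OH, while the hindered conjugated ester, the alkenes and the inductively deactivated tertiary alcohol survive and no stereocentre is touched.

Step 7
Reactants: 12 (3R,4S,5R,9S)-3,5-dihydroxy-5,9-dimethylundeca-1,10-dien-4-yl (E)-3-methylpent-2-enoate; 13 acryloyl chloride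
Product: 14 (3R,4S,5R,9S)-3-(acryloyloxy)-5-hydroxy-5,9-dimethylundeca-1,10-dien-4-yl (E)-3-methylpent-2-enoate
Conditions: 13, i-Pr2NEt, CH2Cl2, −78 to 0 °C
Reagents that add atoms: acryloyl chloride (13) C=CC(=O)Cl
Why: O-acylation with an acid chloride takes the secondary allylic C8–OH only, forming the C8–O–C12 bond of the future lactone, because the tertiary alcohol does not react at low temperature.

Step 8
Reactants: 14 (3R,4S,5R,9S)-3-(acryloyloxy)-5-hydroxy-5,9-dimethylundeca-1,10-dien-4-yl (E)-3-methylpent-2-enoate; 15 formaldehyde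
Product: 16 (3R,4S,5R,9S)-5-hydroxy-3-{[2-(hydroxymethyl)acryloyl]oxy}-5,9-dimethylundeca-1,10-dien-4-yl (E)-3-methylpent-2-enoate
Conditions: aq. HCHO (37 %), DABCO (1 equiv), 1,4-dioxane/H2O 1:1, rt
Reagents that add atoms: formaldehyde (15) C=O
Why: In the Morita–Baylis–Hillman reaction DABCO adds only to the β-unsubstituted acrylate, the zwitterionic enolate traps formaldehyde, and loss of DABCO returns the 2-(hydroxymethyl)acrylate, which installs C13 with its free OH and needs no protecting group.

Step 9
Reactants: 16 (3R,4S,5R,9S)-5-hydroxy-3-{[2-(hydroxymethyl)acryloyl]oxy}-5,9-dimethylundeca-1,10-dien-4-yl (E)-3-methylpent-2-enoate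
Product: 17 C5,C6-epoxide of 16 (about 1:1 at C5)
Conditions: mCPBA (1.1 equiv), CH2Cl2, 0 °C to rt
Reagents that add atoms: 3-chloroperbenzoic acid O=C(OO)c1cccc(Cl)c1
Why: The electrophilic Prilezhaev epoxidation picks the only electron-rich alkene (C5=C6) because the others are conjugated to carbonyls or deactivated by allylic acyloxy groups, and the C5 epimers do not matter because C5 later becomes a ketone.

Step 10
Reactants: 17 C5,C6-epoxide of 16
Product: 18 (5R)-3-(hydroxymethyl)furan-2(5H)-one carrying the C9–C4 chain at C8 (butenolide epoxide)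
Conditions: second-generation Hoveyda–Grubbs catalyst (5 mol %), toluene (5 mM), 80 °C
Reagents that add atoms: none
Why: Ring-closing metathesis of the allylic 2-substituted acrylate forms the five-membered butenolide (C7=C11) with loss of ethene, the already epoxidised west end cannot interfere, and C8 is not touched.

Step 11
Reactants: 18 butenolide epoxide
Product: 19 13-membered oxacycle in which a C13–O–C6 ether bridges the butenolide, with C5–OH as both epimers
Conditions: cyclic oligo[(salen)Co(OTs)] (salen = N,N′-bis(3,5-di-tert-butylsalicylidene)cyclohexane-1,2-diaminate units linked by heptanedioate diesters), both antipodes 1:1, 8 mol % Co in all, 4 Å MS, MeCN/CH2Cl2 1:1, slow addition to 1 mM, 23 °C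
Reagents that add atoms: none
Why: Proposed new method: this is a macrocyclising hydroxy-epoxide opening by cooperative bimetallic (salen)Co catalysis, in which one trivalent cobalt centre of the oligomer activates the terminal epoxide as a Lewis acid while a neighbouring centre holds the primary C13–OH as its alkoxide, so both chain ends sit on one catalyst molecule and the alkoxide attacks unhindered C6 by SN2 to forge the C6–O bond and a nearly strain-free 13-membered ring; the tertiary C10–OH is too hindered to bind, the neutral medium spares the base-labile butenolide and C9 ester, and both C5 epimers react because both catalyst antipodes are present; the closest known reactions are the (salen)Co-catalysed intermolecular alcoholysis of terminal epoxides and the cyclisation of epoxy alcohols to five- to seven-membered ethers.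

Step 12
Reactants: 19 13-membered oxacycle alcohol
Product: 20 13-membered α-(allyloxy) ketone (C5=O)
Conditions: Dess–Martin periodinane, CH2Cl2, rt
Reagents that add atoms: none
Why: Dess–Martin oxidation converts the only secondary alcohol (both C5 epimers converge on one ketone) under nearly neutral conditions that do not epimerise C4 or C8 and leave the tertiary alcohol alone.

Step 13
Reactants: 20 13-membered α-(allyloxy) ketone
Product: 23 (4S,6S,7S,8R,9S,10R)-6,10-dihydroxy-9-[(E)-3-methylpent-2-enoyloxy]-5-oxogermacr-11(13)-en-8,12-olide, via boron enolate 21 (not isolated), via bis-borinate 22 (not isolated)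
Conditions: n-Bu2BOTf (2.3 equiv), i-Pr2NEt (3 equiv), CH2Cl2, −78 to −10 °C; pH 7 buffer/MeOH, 0 °C
Reagents that add atoms: none
Why: This is a [2,3]-Wittig rearrangement in its boron-enolate variant, used as a 13→10 ring contraction: soft enolisation occurs only at the activated C6H2 so C4 is safe, nucleophilic C6 attacks electrophilic C7 of the butenolide on the face anti to C9 to give the trans ring fusion (7S), the acyl group sits exo in the envelope transition state as expected for an E-type allyl terminus giving the anti product (6S), and cleavage of the C13–O bond releases C6–OH and the exocyclic methylene.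

**Compound list**
1 | (S)-3,7-dimethylocta-1,6-diene | C=C[C@@H](C)CCC=C(C)C | starting material
2 | (2E,6S)-2,6-dimethylocta-2,7-dien-1-ol | C=C[C@@H](C)CC/C=C(\C)CO | intermediate
3 | (2E,6S)-2,6-dimethylocta-2,7-dienal | C=C[C@@H](C)CC/C=C(\C)C=O | intermediate
4 | allyl methoxymethyl ether | C=CCOCOC | starting material
5 | (Z)-[3-(methoxymethoxy)allyl]diisopinocampheylborane | COCO/C=C\CB([C@@H]1C[C@@H]2C[C@H]([C@H]1C)C2(C)C)[C@@H]1C[C@@H]2C[C@H]([C@H]1C)C2(C)C | intermediate
6 | diisopinocampheylborinate of 7 (C9–O–B) | C=C[C@@H](C)CC/C=C(\C)[C@@H](OB([C@@H]1C[C@@H]2C[C@H]([C@H]1C)C2(C)C)[C@@H]1C[C@@H]2C[C@H]([C@H]1C)C2(C)C)[C@H](OCOC)C=C | intermediate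
7 | (3R,4R,5E,9S)-3-(methoxymethoxy)-5,9-dimethylundeca-1,5,10-trien-4-ol | C=C[C@@H](C)CC/C=C(\C)[C@@H](O)[C@H](OCOC)C=C | intermediate
8 | (3R,4S,5S,6S,9S)-5,6-epoxy-3-(methoxymethoxy)-5,9-dimethylundeca-1,10-dien-4-ol | C=C[C@@H](C)CC[C@@H]1O[C@@]1(C)[C@@H](O)[C@H](OCOC)C=C | intermediate
9 | (3R,4S,5R,9S)-3-(methoxymethoxy)-5,9-dimethylundeca-1,10-diene-4,5-diol | C=C[C@@H](C)CCC[C@@](C)(O)[C@@H](O)[C@H](OCOC)C=C | intermediate
10 | (E)-3-methylpent-2-enoic acid | OC(=O)/C=C(\C)CC | starting material
11 | C9 (E)-3-methylpent-2-enoate of 9 | C=C[C@@H](C)CCC[C@@](C)(O)[C@@H](OC(=O)/C=C(\C)CC)[C@H](OCOC)C=C | intermediate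
12 | C8 alcohol (MOM removed) | C=C[C@@H](C)CCC[C@@](C)(O)[C@@H](OC(=O)/C=C(\C)CC)[C@H](O)C=C | intermediate
13 | acryloyl chloride | C=CC(=O)Cl | starting material
14 | C8 acrylate | C=C[C@@H](C)CCC[C@@](C)(O)[C@@H](OC(=O)/C=C(\C)CC)[C@H](OC(=O)C=C)C=C | intermediate
15 | formaldehyde | C=O | starting material
16 | C8 2-(hydroxymethyl)acrylate | C=C[C@@H](C)CCC[C@@](C)(O)[C@@H](OC(=O)/C=C(\C)CC)[C@H](OC(=O)C(=C)CO)C=C | intermediate
17 | C5,C6-epoxide of 16 (C5 not defined, about 1:1) | C1OC1[C@@H](C)CCC[C@@](C)(O)[C@@H](OC(=O)/C=C(\C)CC)[C@H](OC(=O)C(=C)CO)C=C | intermediate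
18 | 3-(hydroxymethyl)butenolide epoxide (C5 not defined) | C1OC1[C@@H](C)CCC[C@@](C)(O)[C@@H](OC(=O)/C=C(\C)CC)[C@@H]2OC(=O)C(CO)=C2 | intermediate
19 | 13-membered oxacycle alcohol (C5 not defined) | OC1[C@@H](C)CCC[C@@](C)(O)[C@@H](OC(=O)/C=C(\C)CC)[C@@H]2OC(=O)C(=C2)COC1 | intermediate
20 | 13-membered α-(allyloxy) ketone | O=C1[C@@H](C)CCC[C@@](C)(O)[C@@H](OC(=O)/C=C(\C)CC)[C@@H]2OC(=O)C(=C2)COC1 | intermediate
21 | C5–C6 dibutylboron enolate, C10–O–BBu2 (enolate geometry not fixed) | CCCCB(CCCC)OC=1[C@@H](C)CCC[C@@](C)(OB(CCCC)CCCC)[C@@H](OC(=O)/C=C(\C)CC)[C@@H]2OC(=O)C(=C2)COC=1 | intermediate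
22 | C6,C10-bis(dibutylborinate) of 23 | C=C1C(=O)O[C@@H]2[C@@H]1[C@H](OB(CCCC)CCCC)C(=O)[C@@H](C)CCC[C@@](C)(OB(CCCC)CCCC)[C@H]2OC(=O)/C=C(\C)CC | intermediate
23 | CNP0197047.1, (4S,6S,7S,8R,9S,10R)-6,10-dihydroxy-9-[(E)-3-methylpent-2-enoyloxy]-5-oxogermacr-11(13)-en-8,12-olide | C=C1C(=O)O[C@@H]2[C@@H]1[C@H](O)C(=O)[C@@H](C)CCC[C@@](C)(O)[C@H]2OC(=O)/C=C(\C)CC | target

**Step count:** 13 steps in total. The longest linear sequence is 13 steps, from 1.

**Steps most likely to fail**

Step 11 (the new macrocyclising epoxide opening). The risks are oligomerisation, slow turnover at 1 mM, and hydrolysis of the epoxide by adventitious water. The fallback closes the large ring by an established lactonisation instead of an etherification. It sets out from 11, whose C5=C6 vinyl group is epoxidised with mCPBA to the west epoxide F1. The epoxide is opened intermolecularly at C6 with tert-butyl 2-(hydroxymethyl)acrylate under (salen)Co(OTs), a known alcoholysis, to the hydroxy ether F2. Dess–Martin oxidation then gives the keto ether F3. TFA/CH2Cl2/H2O removes the MOM and tert-butyl groups together to give the seco acid F4. Shiina lactonisation (2-methyl-6-nitrobenzoic anhydride, DMAP, high dilution) closes the C8–O–C12 bond to the 14-membered macrolactone F5. RCM between the C8 vinyl group and the C11 methylene then builds the butenolide and returns to the route at 20.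

Step 13 (ring contraction). The risks are vinylogous E1cB loss of the C9 carboxylate or C8 epimerisation through the butenolide dienolate, a competing [3,3] shift that would form a C5–C7 bond, and only a modest driving force. The fallback gives up the ether tether and closes the ten-membered ring directly by a known Barbier allylation with a 3-(bromomethyl)butenolide. It sets out from 18, which CBr4/PPh3 converts into the bromomethyl butenolide epoxide F6. Catalytic HClO4 in THF/H2O hydrolyses the epoxide to the C5,C6-diol F7. IBX in DMSO oxidises both carbinols without C–C cleavage to the keto aldehyde F8. Indium metal in THF/H2O at 1 mM then joins C7 to the aldehyde carbon C6 chemoselectively, giving the anti adduct by attack anti to C9. This comes back to the route at 23.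

Step 8 (Baylis–Hillman reaction on a hindered secondary acrylate). The risks are a very slow reaction, ether dimers and ester hydrolysis. The fallback brings C13 in together with the acyl group. It sets out from 12, which is esterified (DIC, DMAP) with 2-{[(tert-butyldimethylsilyl)oxy]methyl}acrylic acid, made from ethyl 2-(hydroxymethyl)acrylate with TBSCl and then LiOH, to give the silyl ether F9. HF·pyridine in THF frees the alcohol and returns to the route at 16.

**Further compounds**
F1 | step 11 | C5,C6-epoxide of 11 (C5 not defined) | C1OC1[C@@H](C)CCC[C@@](C)(O)[C@@H](OC(=O)/C=C(\C)CC)[C@H](OCOC)C=C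
F2 | step 11 | C6–O–C13 hydroxy ether, tert-butyl ester (C5 not defined) | C=C(COCC(O)[C@@H](C)CCC[C@@](C)(O)[C@@H](OC(=O)/C=C(\C)CC)[C@H](OCOC)C=C)C(=O)OC(C)(C)C
F3 | step 11 | C5 keto ether, tert-butyl ester | C=C(COCC(=O)[C@@H](C)CCC[C@@](C)(O)[C@@H](OC(=O)/C=C(\C)CC)[C@H](OCOC)C=C)C(=O)OC(C)(C)C
F4 | step 11 | seco acid (C8–OH, C12 acid) | C=C(COCC(=O)[C@@H](C)CCC[C@@](C)(O)[C@@H](OC(=O)/C=C(\C)CC)[C@H](O)C=C)C(=O)O
F5 | step 11 | 14-membered macrolactone | C=C[C@H]1OC(=O)C(=C)COCC(=O)[C@@H](C)CCC[C@@](C)(O)[C@H]1OC(=O)/C=C(\C)CC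
F6 | step 13 | 3-(bromomethyl)butenolide epoxide (C5 not defined) | C1OC1[C@@H](C)CCC[C@@](C)(O)[C@@H](OC(=O)/C=C(\C)CC)[C@@H]2OC(=O)C(CBr)=C2
F7 | step 13 | 3-(bromomethyl)butenolide C5,C6-diol (C5 not defined) | OCC(O)[C@@H](C)CCC[C@@](C)(O)[C@@H](OC(=O)/C=C(\C)CC)[C@@H]2OC(=O)C(CBr)=C2
F8 | step 13 | 3-(bromomethyl)butenolide C5-keto C6-aldehyde | O=CC(=O)[C@@H](C)CCC[C@@](C)(O)[C@@H](OC(=O)/C=C(\C)CC)[C@@H]2OC(=O)C(CBr)=C2
F9 | step 8 | C8 2-(silyloxymethyl)acrylate | C=C[C@@H](C)CCC[C@@](C)(O)[C@@H](OC(=O)/C=C(\C)CC)[C@H](OC(=O)C(=C)CO[Si](C)(C)C(C)(C)C)C=C
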